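Both halves contain the same six-membered ring at two hydration levels: the C3a=C7a double bond of the eastern 4,5,6,7-tetrahydro-2-benzofuran-1(3H)-one is the dehydrated form of the western C2(OH)(CH2O)–C1H(CO2H) aldol unit. Everything therefore rests on one disconnection of that bond, which gives the acyclic 7-oxo aldehyde 10 (isopropyl and nitromethyl stereocentres from two amine-catalysed Michael additions). An L-proline-catalysed 6-enolexo aldolization joins the aldehyde α-carbon to the silyloxymethyl-ketone carbon, closes the carbocycle and sets the tertiary carbinol and its neighbour in one operation. Dehydration and lactonization of the common aldol give the eastern acid; the intact aldol gives the western diol; esterification and deprotection complete the target.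

Key step: step 6

Remark: the eastern lactone is discussed with 2-benzofuran-1(3H)-one numbering (C1 = lactone C=O, C3 = OCH2, C3a/C7a = ring-fusion carbons), whereas substituent names of the type "3-oxo-…-2-benzofuran-4-yl" follow the lowest-locant rule. Both enantiomers of the diarylprolinol ether catalysts are taken as commercial.

Step 1
Reactants: 1 (tert-butyldimethylsilyloxy)acetaldehyde; 2 vinylmagnesium bromide
Product: 3 rac-1-[(tert-butyldimethylsilyl)oxy]but-3-en-2-ol
Conditions: THF, −78 → 0 °C; then H2O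
Reagents that add atoms: none
Why: Grignard 1,2-addition of the vinyl group to the aldehyde; the carbinol centre is removed in step 2, so no stereocontrol is needed.

Step 2
Reactants: 3 rac-1-[(tert-butyldimethylsilyl)oxy]but-3-en-2-ol
Product: 4 1-[(tert-butyldimethylsilyl)oxy]but-3-en-2-one
Conditions: Dess–Martin periodinane, CH2Cl2, 0 °C; used at once
Reagents that add atoms: none
Why: Dess–Martin oxidation of a secondary allylic alcohol under neutral conditions should give the polymerisation-prone vinyl ketone without loss of the silyl ether.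

Step 3
Reactants: 5 3-methylbutanal; 4 1-[(tert-butyldimethylsilyl)oxy]but-3-en-2-one
Product: 6 (2R)-6-[(tert-butyldimethylsilyl)oxy]-2-isopropyl-5-oxohexanal
Conditions: (R)-2-(methoxydiphenylmethyl)pyrrolidine (5 mol %), ethyl 3,4-dihydroxybenzoate (20 mol %), neat (3 equiv 5), 4 °C
Reagents that add atoms: none
Why: Enamine-catalysed Michael addition of an aldehyde to a vinyl ketone; the (E)-enamine of the (R)-diarylprolinol ether is attacked on the face away from the diarylmethyl group, which should set the 2R centre.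

Step 4
Reactants: 6 (2R)-6-[(tert-butyldimethylsilyl)oxy]-2-isopropyl-5-oxohexanal; 7 (triphenylphosphoranylidene)acetaldehyde
Product: 8 (2E,4R)-8-[(tert-butyldimethylsilyl)oxy]-4-isopropyl-7-oxooct-2-enal
Conditions: toluene, 80 °C
Reagents that add atoms: none
Why: Wittig olefination with a stabilised formyl ylide, which should react with the aldehyde and not the ketone and give the E-enal without touching the α-stereocentre.

Step 5
Reactants: 8 (2E,4R)-8-[(tert-butyldimethylsilyl)oxy]-4-isopropyl-7-oxooct-2-enal; 9 nitromethane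
Product: 10 (3S,4R)-8-[(tert-butyldimethylsilyl)oxy]-4-isopropyl-3-(nitromethyl)-7-oxooctanal
Conditions: (S)-2-[diphenyl(trimethylsilyloxy)methyl]pyrrolidine (10 mol %), PhCO2H (20 mol %), MeNO2 (5 equiv), MeOH, rt
Reagents that add atoms: none
Why: Iminium-catalysed Michael addition of nitromethane to an enal; the (S)-catalyst shields one face of the s-trans iminium ion, so the 3S centre should arise under catalyst control that overrides the weak bias of the neighbouring isopropyl centre.

Step 6
Reactants: 10 (3S,4R)-8-[(tert-butyldimethylsilyl)oxy]-4-isopropyl-3-(nitromethyl)-7-oxooctanal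
Product: 11 (1S,2S,5R,6R)-2-{[(tert-butyldimethylsilyl)oxy]methyl}-2-hydroxy-5-isopropyl-6-(nitromethyl)cyclohexane-1-carbaldehyde
Conditions: L-proline (20 mol %), DMSO (0.05 M), rt
Reagents that add atoms: none
Why: L-Proline condenses with the aldehyde of 10 to the (E)-enamine, whose α-carbon (future C1 of the western ring and C7a of the butenolide) adds to the ketone carbon (future C2 and C3a) while the proline CO2H hydrogen-bonds the ketone oxygen, and hydrolysis then releases 11; this is the amine-catalysed intramolecular aldol of a dicarbonyl compound, applied to a 7-oxo aldehyde. The cyclohexane closes in the 6-(enolexo)-exo-trig mode. The new CH(CHO) centre is set by a chair transition state with isopropyl, nitromethyl and the enamine all equatorial (A1,3 strain forbids an axial enamine), and this sense is the one the enamine face of L-proline prefers, so substrate and catalyst are matched. The tertiary carbinol is set by the hydrogen bond: the nitrogen of the (E)-enamine and its CO2H lie beside the equatorial site of the ketone carbon, so the ketone oxygen should be equatorial and CH2OTBS axial, giving OH trans and CH2O cis to CHO. The step needs the aldehyde enamine to react in preference to ketone enamines and the nitronate, which the much faster condensation of the aldehyde, the absence of base and high dilution should secure; the enamine of the α-silyloxy ketone is expected on the oxygenated side, from which only an eight-membered ring could form.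

Step 7
Reactants: 11 (1S,2S,5R,6R)-2-{[(tert-butyldimethylsilyl)oxy]methyl}-2-hydroxy-5-isopropyl-6-(nitromethyl)cyclohexane-1-carbaldehyde
Product: 12 (1S,2S,5R,6R)-2-{[(tert-butyldimethylsilyl)oxy]methyl}-2-hydroxy-5-isopropyl-6-(nitromethyl)cyclohexane-1-carboxylic acid
Conditions: NaClO2, NaH2PO4, 2-methyl-2-butene, t-BuOH/H2O, 0 °C → rt
Reagents that add atoms: sodium chlorite [Na+].[O-]Cl=O
Why: Pinnick oxidation converts the sensitive β-hydroxy aldehyde into the acid at pH 3–4 without retro-aldol cleavage, epimerisation or loss of the silyl ether.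

Step 8
Reactants: 12 (1S,2S,5R,6R)-2-{[(tert-butyldimethylsilyl)oxy]methyl}-2-hydroxy-5-isopropyl-6-(nitromethyl)cyclohexane-1-carboxylic acid
Product: 13 tert-butyl (1S,2S,5R,6R)-2-{[(tert-butyldimethylsilyl)oxy]methyl}-2-hydroxy-5-isopropyl-6-(nitromethyl)cyclohexane-1-carboxylate
Conditions: Cl3CC(=NH)OtBu, CH2Cl2/cyclohexane, rt
Reagents that add atoms: tert-butyl 2,2,2-trichloroacetimidate CC(C)(C)OC(=N)C(Cl)(Cl)Cl
Why: Acid-free tert-butylation of a carboxylic acid with the trichloroacetimidate, which should leave the tertiary alcohol and the TBS ether alone; the tert-butyl ester is chosen because it resists lactonization by the cis CH2OH that is unveiled later.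

Step 9
Reactants: 13 tert-butyl (1S,2S,5R,6R)-2-{[(tert-butyldimethylsilyl)oxy]methyl}-2-hydroxy-5-isopropyl-6-(nitromethyl)cyclohexane-1-carboxylate
Product: 15 tert-butyl (1S,2S,5R,6R)-2-{[(tert-butyldimethylsilyl)oxy]methyl}-6-formyl-2-hydroxy-5-isopropylcyclohexane-1-carboxylate, via sodium nitronate 14 (not isolated)
Conditions: NaOMe (1.05 equiv), MeOH, 0 °C; O3, −78 °C; N2 purge, pH 7 buffer
Reagents that add atoms: ozone [O-][O+]=O; sodium methoxide C[O-].[Na+]
Why: Nef reaction by ozonolysis of the nitronate C=N bond, which should give the aldehyde without over-oxidation; the equatorial formyl group is the thermodynamic epimer, so the centre should hold.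

Step 10
Reactants: 16 tert-butyl (diethoxyphosphoryl)acetate; 17 formaldehyde
Product: 18 rac-tert-butyl 2-(diethoxyphosphoryl)-3-hydroxypropanoate
Conditions: 37% aq HCHO (1.0 equiv), K2CO3 (cat.), THF, 0 °C
Reagents that add atoms: none
Why: Base-catalysed aldol-type hydroxymethylation of the doubly activated methylene; one equivalent of formaldehyde at low temperature should stop at the mono-adduct.

Step 11
Reactants: 18 rac-tert-butyl 2-(diethoxyphosphoryl)-3-hydroxypropanoate
Product: 19 rac-tert-butyl 3-[(tert-butyldiphenylsilyl)oxy]-2-(diethoxyphosphoryl)propanoate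
Conditions: TBDPSCl, imidazole, DMF, rt
Reagents that add atoms: tert-butyldiphenylsilyl chloride CC(C)(C)[Si](Cl)(c1ccccc1)c1ccccc1
Why: Silylation of the primary alcohol blocks collapse of the β-hydroxy phosphonate to an acrylate and installs an ether that survives the later acid steps.

Step 12
Reactants: 15 tert-butyl (1S,2S,5R,6R)-2-{[(tert-butyldimethylsilyl)oxy]methyl}-6-formyl-2-hydroxy-5-isopropylcyclohexane-1-carboxylate; 19 rac-tert-butyl 3-[(tert-butyldiphenylsilyl)oxy]-2-(diethoxyphosphoryl)propanoate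
Product: 20 tert-butyl (1S,2S,5R,6S)-6-[(1E)-3-tert-butoxy-2-{[(tert-butyldiphenylsilyl)oxy]methyl}-3-oxoprop-1-en-1-yl]-2-{[(tert-butyldimethylsilyl)oxy]methyl}-2-hydroxy-5-isopropylcyclohexane-1-carboxylate
Conditions: 19, NaH, THF, 0 °C; then 15, 0 °C → rt
Reagents that add atoms: none
Why: Horner–Wadsworth–Emmons olefination of an α-branched aldehyde with an α-substituted phosphonoacetate, which should give the E (tiglate-type) enoate with the ring carbon trans to the ester.

Step 13
Reactants: 20 tert-butyl (1S,2S,5R,6S)-6-[(1E)-3-tert-butoxy-2-{[(tert-butyldiphenylsilyl)oxy]methyl}-3-oxoprop-1-en-1-yl]-2-{[(tert-butyldimethylsilyl)oxy]methyl}-2-hydroxy-5-isopropylcyclohexane-1-carboxylate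
Product: 21 tert-butyl (5R,6S)-6-[(1E)-3-tert-butoxy-2-{[(tert-butyldiphenylsilyl)oxy]methyl}-3-oxoprop-1-en-1-yl]-2-{[(tert-butyldimethylsilyl)oxy]methyl}-5-isopropylcyclohex-1-ene-1-carboxylate
Conditions: Burgess reagent, toluene, 60 °C
Reagents that add atoms: none
Why: Burgess dehydration of the tertiary β-hydroxy ester by syn-elimination through the sulfamate, using the cis, ester-acidified axial hydrogen at C1, should give the conjugated tetrasubstituted enoate.

Step 14
Reactants: 21 tert-butyl (5R,6S)-6-[(1E)-3-tert-butoxy-2-{[(tert-butyldiphenylsilyl)oxy]methyl}-3-oxoprop-1-en-1-yl]-2-{[(tert-butyldimethylsilyl)oxy]methyl}-5-isopropylcyclohex-1-ene-1-carboxylate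
Product: 23 (2E)-2-{[(tert-butyldiphenylsilyl)oxy]methyl}-3-[(4S,5R)-5-isopropyl-3-oxo-1,3,4,5,6,7-hexahydro-2-benzofuran-4-yl]prop-2-enoic acid, via hydroxy diacid 22 (not isolated)
Conditions: TFA/CH2Cl2 (1:2), H2O (5 equiv), 0 °C → rt
Reagents that add atoms: none
Why: Acidolysis of both tert-butyl esters and the TBS ether (the TBDPS ether should tolerate aqueous TFA) unveils the cis γ-hydroxy enoic acid, which should lactonize spontaneously to the butenolide; a β,γ-alkene isomer carried over from step 13 is expected to equilibrate to the same conjugated lactone under the acid.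

Step 15
Reactants: 20 tert-butyl (1S,2S,5R,6S)-6-[(1E)-3-tert-butoxy-2-{[(tert-butyldiphenylsilyl)oxy]methyl}-3-oxoprop-1-en-1-yl]-2-{[(tert-butyldimethylsilyl)oxy]methyl}-2-hydroxy-5-isopropylcyclohexane-1-carboxylate
Product: 24 tert-butyl (1S,2S,5R,6S)-6-[(1E)-3-tert-butoxy-2-{[(tert-butyldiphenylsilyl)oxy]methyl}-3-oxoprop-1-en-1-yl]-2-hydroxy-2-(hydroxymethyl)-5-isopropylcyclohexane-1-carboxylate
Conditions: HF·pyridine, pyridine, THF, 0 °C
Reagents that add atoms: none
Why: Buffered HF·pyridine cleaves a primary TBS ether much faster than a TBDPS ether, and the bulky tert-butyl ester should resist lactonization by the freed cis CH2OH.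

Step 16
Reactants: 23 (2E)-2-{[(tert-butyldiphenylsilyl)oxy]methyl}-3-[(4S,5R)-5-isopropyl-3-oxo-1,3,4,5,6,7-hexahydro-2-benzofuran-4-yl]prop-2-enoic acid; 24 tert-butyl (1S,2S,5R,6S)-6-[(1E)-3-tert-butoxy-2-{[(tert-butyldiphenylsilyl)oxy]methyl}-3-oxoprop-1-en-1-yl]-2-hydroxy-2-(hydroxymethyl)-5-isopropylcyclohexane-1-carboxylate
Product: 26 fully protected dimer ester, via Yamaguchi mixed anhydride 25 (not isolated)
Conditions: 2,4,6-Cl3C6H2COCl, Et3N, THF, rt; then 24, DMAP, toluene, rt
Reagents that add atoms: 2,4,6-trichlorobenzoyl chloride O=C(Cl)c1c(Cl)cc(Cl)cc1Cl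
Why: Yamaguchi esterification, suited to a hindered α-branched acrylic acid, should acylate the primary hydroxyl of the diol through the mixed anhydride and leave the tertiary hydroxyl free.

Step 17
Reactants: 26 fully protected dimer ester
Product: 27 bis-TBDPS ether of the target
Conditions: TFA/CH2Cl2 (1:4), 0 °C → rt
Reagents that add atoms: none
Why: Acidolysis of the two tert-butyl esters; the TBDPS ethers, the linking ester, the butenolide and the tertiary alcohol (flanked by two electron-withdrawing groups) should survive.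

Step 18
Reactants: 27 bis-TBDPS ether of the target
Product: 28 CNP0071646.2 (target)
Conditions: HF·pyridine, THF, 0 °C → rt
Reagents that add atoms: none
Why: Fluoride cleavage of the two primary allylic TBDPS ethers under mildly acidic, non-basic conditions avoids acyl migration and retro-aldol cleavage of the free β-hydroxy acid.

Compound list
1 | (tert-butyldimethylsilyloxy)acetaldehyde | O=CCO[Si](C)(C)C(C)(C)C | starting material
2 | vinylmagnesium bromide | C=C[Mg]Br | starting material
3 | rac-1-[(tert-butyldimethylsilyl)oxy]but-3-en-2-ol | C=CC(O)CO[Si](C)(C)C(C)(C)C | intermediate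
4 | 1-[(tert-butyldimethylsilyl)oxy]but-3-en-2-one | C=CC(=O)CO[Si](C)(C)C(C)(C)C | intermediate
5 | 3-methylbutanal | CC(C)CC=O | starting material
6 | (2R)-6-[(tert-butyldimethylsilyl)oxy]-2-isopropyl-5-oxohexanal | CC(C)[C@H](C=O)CCC(=O)CO[Si](C)(C)C(C)(C)C | intermediate
7 | (triphenylphosphoranylidene)acetaldehyde | O=CC=P(c1ccccc1)(c1ccccc1)c1ccccc1 | starting material
8 | (2E,4R)-8-[(tert-butyldimethylsilyl)oxy]-4-isopropyl-7-oxooct-2-enal | CC(C)[C@H](/C=C/C=O)CCC(=O)CO[Si](C)(C)C(C)(C)C | intermediate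
9 | nitromethane | C[N+](=O)[O-] | starting material
10 | (3S,4R)-8-[(tert-butyldimethylsilyl)oxy]-4-isopropyl-3-(nitromethyl)-7-oxooctanal | [O-][N+](=O)C[C@H]([C@@H](C(C)C)CCC(=O)CO[Si](C)(C)C(C)(C)C)CC=O | intermediate
11 | (1S,2S,5R,6R)-2-{[(tert-butyldimethylsilyl)oxy]methyl}-2-hydroxy-5-isopropyl-6-(nitromethyl)cyclohexane-1-carbaldehyde | CC(C)[C@H]1CC[C@@](O)(CO[Si](C)(C)C(C)(C)C)[C@@H](C=O)[C@@H]1C[N+](=O)[O-] | intermediate
12 | (1S,2S,5R,6R)-2-{[(tert-butyldimethylsilyl)oxy]methyl}-2-hydroxy-5-isopropyl-6-(nitromethyl)cyclohexane-1-carboxylic acid | CC(C)[C@H]1CC[C@@](O)(CO[Si](C)(C)C(C)(C)C)[C@@H](C(=O)O)[C@@H]1C[N+](=O)[O-] | intermediate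
13 | tert-butyl (1S,2S,5R,6R)-2-{[(tert-butyldimethylsilyl)oxy]methyl}-2-hydroxy-5-isopropyl-6-(nitromethyl)cyclohexane-1-carboxylate | CC(C)[C@H]1CC[C@@](O)(CO[Si](C)(C)C(C)(C)C)[C@@H](C(=O)OC(C)(C)C)[C@@H]1C[N+](=O)[O-] | intermediate
14 | sodium nitronate (aci-nitro sodium salt of the nitro ester, ring stereocentres unchanged) | CC(C)[C@H]1CC[C@@](O)(CO[Si](C)(C)C(C)(C)C)[C@@H](C(=O)OC(C)(C)C)[C@@H]1C=[N+]([O-])[O-].[Na+] | intermediate
15 | tert-butyl (1S,2S,5R,6R)-2-{[(tert-butyldimethylsilyl)oxy]methyl}-6-formyl-2-hydroxy-5-isopropylcyclohexane-1-carboxylate | CC(C)[C@H]1CC[C@@](O)(CO[Si](C)(C)C(C)(C)C)[C@@H](C(=O)OC(C)(C)C)[C@@H]1C=O | intermediate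
16 | tert-butyl (diethoxyphosphoryl)acetate | CCOP(=O)(CC(=O)OC(C)(C)C)OCC | starting material
17 | formaldehyde (37% aqueous solution) | C=O | starting material
18 | rac-tert-butyl 2-(diethoxyphosphoryl)-3-hydroxypropanoate | CCOP(=O)(OCC)C(CO)C(=O)OC(C)(C)C | intermediate
19 | rac-tert-butyl 3-[(tert-butyldiphenylsilyl)oxy]-2-(diethoxyphosphoryl)propanoate | CCOP(=O)(OCC)C(CO[Si](c1ccccc1)(c1ccccc1)C(C)(C)C)C(=O)OC(C)(C)C | intermediate
20 | tert-butyl (1S,2S,5R,6S)-6-[(1E)-3-tert-butoxy-2-{[(tert-butyldiphenylsilyl)oxy]methyl}-3-oxoprop-1-en-1-yl]-2-{[(tert-butyldimethylsilyl)oxy]methyl}-2-hydroxy-5-isopropylcyclohexane-1-carboxylate | CC(C)[C@H]1CC[C@@](O)(CO[Si](C)(C)C(C)(C)C)[C@@H](C(=O)OC(C)(C)C)[C@@H]1/C=C(\CO[Si](c2ccccc2)(c2ccccc2)C(C)(C)C)C(=O)OC(C)(C)C | intermediate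
21 | tert-butyl (5R,6S)-6-[(1E)-3-tert-butoxy-2-{[(tert-butyldiphenylsilyl)oxy]methyl}-3-oxoprop-1-en-1-yl]-2-{[(tert-butyldimethylsilyl)oxy]methyl}-5-isopropylcyclohex-1-ene-1-carboxylate | CC(C)[C@H]1CCC(CO[Si](C)(C)C(C)(C)C)=C(C(=O)OC(C)(C)C)[C@@H]1/C=C(\CO[Si](c2ccccc2)(c2ccccc2)C(C)(C)C)C(=O)OC(C)(C)C | intermediate
22 | hydroxy diacid: (5R,6S)-6-[(1E)-2-carboxy-3-[(tert-butyldiphenylsilyl)oxy]prop-1-en-1-yl]-2-(hydroxymethyl)-5-isopropylcyclohex-1-ene-1-carboxylic acid | CC(C)[C@H]1CCC(CO)=C(C(=O)O)[C@@H]1/C=C(\CO[Si](c2ccccc2)(c2ccccc2)C(C)(C)C)C(=O)O | intermediate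
23 | (2E)-2-{[(tert-butyldiphenylsilyl)oxy]methyl}-3-[(4S,5R)-5-isopropyl-3-oxo-1,3,4,5,6,7-hexahydro-2-benzofuran-4-yl]prop-2-enoic acid | CC(C)[C@H]1CCC2=C(C(=O)OC2)[C@@H]1/C=C(\CO[Si](c3ccccc3)(c3ccccc3)C(C)(C)C)C(=O)O | intermediate
24 | tert-butyl (1S,2S,5R,6S)-6-[(1E)-3-tert-butoxy-2-{[(tert-butyldiphenylsilyl)oxy]methyl}-3-oxoprop-1-en-1-yl]-2-hydroxy-2-(hydroxymethyl)-5-isopropylcyclohexane-1-carboxylate | CC(C)[C@H]1CC[C@@](O)(CO)[C@@H](C(=O)OC(C)(C)C)[C@@H]1/C=C(\CO[Si](c2ccccc2)(c2ccccc2)C(C)(C)C)C(=O)OC(C)(C)C | intermediate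
25 | Yamaguchi mixed anhydride (2,4,6-trichlorobenzoic anhydride of the eastern acid) | CC(C)[C@H]1CCC2=C(C(=O)OC2)[C@@H]1/C=C(\CO[Si](c3ccccc3)(c3ccccc3)C(C)(C)C)C(=O)OC(=O)c4c(Cl)cc(Cl)cc4Cl | intermediate
26 | fully protected dimer ester: the western tert-butyl cyclohexanecarboxylate acylated on its 2-CH2OH by the eastern acid | CC(C)[C@H]1CC[C@@](O)(COC(=O)/C(=C/[C@H]2C3=C(CC[C@@H]2C(C)C)COC3=O)CO[Si](c4ccccc4)(c4ccccc4)C(C)(C)C)[C@@H](C(=O)OC(C)(C)C)[C@@H]1/C=C(\CO[Si](c5ccccc5)(c5ccccc5)C(C)(C)C)C(=O)OC(C)(C)C | intermediate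
27 | bis-TBDPS ether of the target (ring and side-chain carboxylic acids free) | CC(C)[C@H]1CC[C@@](O)(COC(=O)/C(=C/[C@H]2C3=C(CC[C@@H]2C(C)C)COC3=O)CO[Si](c4ccccc4)(c4ccccc4)C(C)(C)C)[C@@H](C(=O)O)[C@@H]1/C=C(\CO[Si](c5ccccc5)(c5ccccc5)C(C)(C)C)C(=O)O | intermediate
28 | CNP0071646.2: (1S,2S,5R,6S)-6-[(1E)-2-carboxy-3-hydroxyprop-1-en-1-yl]-2-hydroxy-2-{[((2E)-2-(hydroxymethyl)-3-[(4S,5R)-5-isopropyl-3-oxo-1,3,4,5,6,7-hexahydro-2-benzofuran-4-yl]prop-2-enoyl)oxy]methyl}-5-isopropylcyclohexane-1-carboxylic acid | CC(C)[C@H]1CC[C@@](O)(COC(=O)/C(=C/[C@H]2C3=C(CC[C@@H]2C(C)C)COC3=O)CO)[C@@H](C(=O)O)[C@@H]1/C=C(\CO)C(=O)O | target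

Total step count: 18. Longest linear sequence: 15 steps (steps 1–9, 12, 13, 14, 16, 17, 18).

Steps most likely to fail

Step 6. Ketone-enamine formation on the ring-methylene side and intermolecular aldolization may compete with the intended ring closure. The hydrogen-bonded transition state has to carry CH2OTBS axially, so facial selectivity at the ketone may erode. The tertiary aldol may also dehydrate under the catalyst. The fallback replaces kinetic hydrogen-bond control by a thermodynamic trap in a temporary ring. It sets out from 10: HF·pyridine would free the hydroxy ketone (3S,4R)-8-hydroxy-4-isopropyl-3-(nitromethyl)-7-oxooctanal F1. Reversible proline-mediated aldolization of F1 should then collect the material as the cis-fused lactol 3a-hydroxy-6-isopropyl-7-(nitromethyl)octahydro-2-benzofuran-1-ol F2, because the adduct with CH2OH cis to CHO closes to the less strained cis-fused hemiacetal and is drained from the aldol equilibrium. Oxidation with TEMPO/PhI(OAc)2 would give the hydroxy lactone 3a-hydroxy-6-isopropyl-7-(nitromethyl)hexahydro-2-benzofuran-1(3H)-one F3. Opening with LiOH (2.2 equiv, THF/H2O, 0 °C) and adjustment to pH 7 with phosphate buffer, which reprotonates the nitronate and keeps the carboxylate, would give the lithium dihydroxy carboxylate F4. Silylation of the dried salt with TBSCl/imidazole in DMF would give the TBS ester/TBS ether F5, and K2CO3 in aqueous methanol would cleave the silyl ester alone, so that the fallback comes back to the route at 12.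

Step 12 (with the reagent from steps 10 and 11). The hydroxymethylation may run on to the acrylate, the phosphonate anion may lose silanolate by β-elimination, and addition to the hindered aldehyde may be slow or incompletely E-selective. The fallback is an aldol/elimination sequence that needs no phosphonate. It sets out from 15: tert-butyl 3-[(tert-butyldiphenylsilyl)oxy]propanoate F6 would be made from tert-butyl 3-hydroxypropanoate with TBDPSCl/imidazole. Its lithium enolate (LDA, THF, −78 °C, 2.2 equiv) would add to the aldehyde to give the β-hydroxy ester aldol adduct F7 as a diastereomer mixture. Selective mesylation of the secondary hydroxyl would give the secondary mesylate F8, and DBU would eliminate by the E1cB path to the thermodynamically preferred E-enoate, coming back to the route at 20.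

Step 16. Base or DMAP may trigger lactonization of the diol onto its cis tert-butyl ester, and acylation of the neopentyl-type primary alcohol by the hindered α-branched acid may be slow. The fallback forms the same ester bond by alkylation instead of acylation, so the primary alcohol is never exposed to acylating conditions. It sets out from 24: cyclodehydration with PPh3/DIAD would give the spiro-epoxide F9 (CH2 axial, oxygen equatorial, retention at the tertiary carbon). The caesium salt of 23 (Cs2CO3, DMF, 70 °C) would then open F9 at the CH2 terminus, coming back to the route at 26.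

Further compounds
F1 | step 6 | (3S,4R)-8-hydroxy-4-isopropyl-3-(nitromethyl)-7-oxooctanal | [O-][N+](=O)C[C@H]([C@@H](C(C)C)CCC(=O)CO)CC=O
F2 | step 6 | cis-fused lactol 3a-hydroxy-6-isopropyl-7-(nitromethyl)octahydro-2-benzofuran-1-ol (ring stereocentres as in 11, anomeric mixture) | CC(C)[C@H]1CC[C@@]2(O)COC(O)[C@H]2[C@@H]1C[N+](=O)[O-]
F3 | step 6 | cis-fused hydroxy lactone 3a-hydroxy-6-isopropyl-7-(nitromethyl)hexahydro-2-benzofuran-1(3H)-one | CC(C)[C@H]1CC[C@@]2(O)COC(=O)[C@H]2[C@@H]1C[N+](=O)[O-]
F4 | step 6 | lithium (1S,2S,5R,6R)-2-hydroxy-2-(hydroxymethyl)-5-isopropyl-6-(nitromethyl)cyclohexane-1-carboxylate | CC(C)[C@H]1CC[C@@](O)(CO)[C@@H](C(=O)[O-])[C@@H]1C[N+](=O)[O-].[Li+]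
F5 | step 6 | tert-butyldimethylsilyl ester of 12 | CC(C)[C@H]1CC[C@@](O)(CO[Si](C)(C)C(C)(C)C)[C@@H](C(=O)O[Si](C)(C)C(C)(C)C)[C@@H]1C[N+](=O)[O-]
F6 | step 12 | tert-butyl 3-[(tert-butyldiphenylsilyl)oxy]propanoate | CC(C)(C)OC(=O)CCO[Si](c1ccccc1)(c1ccccc1)C(C)(C)C
F7 | step 12 | β-hydroxy ester aldol adduct of 15 (side-chain diastereomer mixture) | CC(C)[C@H]1CC[C@@](O)(CO[Si](C)(C)C(C)(C)C)[C@@H](C(=O)OC(C)(C)C)[C@@H]1C(O)C(CO[Si](c2ccccc2)(c2ccccc2)C(C)(C)C)C(=O)OC(C)(C)C
F8 | step 12 | secondary mesylate of the aldol adduct | CC(C)[C@H]1CC[C@@](O)(CO[Si](C)(C)C(C)(C)C)[C@@H](C(=O)OC(C)(C)C)[C@@H]1C(OS(C)(=O)=O)C(CO[Si](c2ccccc2)(c2ccccc2)C(C)(C)C)C(=O)OC(C)(C)C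
F9 | step 16 | spiro-epoxide from the 1,2-diol of 24 | CC(C)[C@H]1CC[C@@]2(CO2)[C@@H](C(=O)OC(C)(C)C)[C@@H]1/C=C(\CO[Si](c3ccccc3)(c3ccccc3)C(C)(C)C)C(=O)OC(C)(C)C
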